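(The numbers in the tables were computed for substances that don't exist.)

At early times the electrophile falls from the whole charge to 66% in 1.33 h, and it falls the same in both earlier runs.

| setting | dawn | midnight | alpha | gamma |
|---|---|---|---|---|
| electrophile | 0.11 M | 0.11 M | 0.11 M | 0.11 M |
| nucleophile | 0.275 M | 0.275 M | 0.275 M | 0.275 M |
| free base | 0.13 M | 0.15 M | 0.120 M | 0.180 M |
| remark | run made earlier | run made earlier |  |  |
| time |  |  | 15 h | 15 h |

| run | time / h | electrophile / % | target / % |
|---|---|---|---|
| dawn | 1.33 | 66 | 29 |
| dawn | 3.00 | 41 | 39 |
| dawn | 6.00 | 16 | 44 |
| dawn | 15.0 | 3 | 45 |
| midnight | 1.33 | 66 | 28 |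
| midnight | 3.00 | 41 | 37 |
| midnight | 6.00 | 16 | 45 |
| midnight | 15.0 | 1 | 42 |

(readings scatter by 1.5 percentage points)

- part of the electrophile that has reacted at the end, alpha
- part of the electrophile that has reacted at the end, gamma
- what raising the concentration of free base from its lowest to its highest value here does to the part of the electrophile that has reacted (changes below 5 percentage points count as none) (no change / it rises / it falls)

- the analysis behind the earlier runs scatters by 1.5 percentage points, standard deviation

*What do you read from those two tables?* That equal spans of time seem to remove equal factors, so I take logarithms and count powers of ten. Between 1.33 h and 6.00 h, the electrophile drops from 66% to 16%, which is 0.615 of a power of ten. That gives the tenfold time τ, the time in which the electrophile shrinks by a factor of ten: 7.59 h. Treating the decay as pseudo-first-order is a reading, and it carries the scatter.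

*And at the asked time?* 15 h is 1.98 tenfold times, so 1.06% remains, which is my own reckoning.

*But alpha has less free base than either run, doesn't it?* Yes, 0.120 M against 0.13 M, so using τ there is an assumption. Still, alpha's free base exceeds its electrophile, by a factor of 1.09. I commit to the same τ for both flasks, hence 98.9% reacted in each and no change.

The forecast says 97% for alpha, 99% for gamma and no change, holding that the “rate is essentially independent of free base”. It sits lower than my figure for alpha.

The flask gives 97.6% for alpha and 97.8% for gamma, a change of 0.2 percentage points, so no change.

    target ⇌ isomer of the product (K = 0.980, k = 7.00 × 10⁻⁵ s⁻¹)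
    acid set free + free base ⇌ salt of the base, settled at all times (K = 2600 M⁻¹)
    nucleophile + acid set free ⇌ protonated nucleophile, settled at all times (K = 90.0 M⁻¹)
    electrophile + nucleophile → acid set free + target (k = 3.40 × 10⁻⁴ M⁻¹ s⁻¹)
    electrophile + target → side product (k = 1.40 × 10⁻⁴ M⁻¹ s⁻¹)

At the end, alpha holds 29% of its free base and 2.4% of its electrophile, so it has passed 1.62 powers of ten rather than 1.98. A run that breaks the forecast's outcome is the neighbour of alpha charged with 0.44 M of electrophile. There free base runs out first, down to 0.69% of its charge. That neighbour keeps 27% of its electrophile, a tenfold time of 26.1 h against τ of 7.59 h.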